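**Plan**
1. Numbering (icetexane): ring A = C1–C5 + C10 (cyclohexane, gem-dimethyl at C4); ring B = C5–C10 + C20 (cycloheptane); ring C = quinone (C8, C9, C11–C14); an oxygen bridges C10 and the hemiketal carbon C7.
2. Cuts: quinone ⇒ trimethoxyarene; C7–C8 (aryl anion onto a γ-lactone carbonyl, which opens ring B and the hemiketal bridge together); C10–C20 (benzyl metal + ring A ketone); then ring A is contracted by returning the C4–C5 bond to C4–C10, giving a 1-alkenyl-2,2-dimethylcyclopentanol.
3. Enabling feature: C10–O and C7=O stand 1,4 across C5–C6, and C5 carries the quaternary C4. This 2-(2-oxoethyl)-3,3-dimethylcyclohexanone array is the product of a vinylogous α-ketol (semipinacol) shift of the ring bond C4–C10 onto C5 of the enal C7(=O)–C6=C5.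
4. Forward order: cyclopentanol → ring A by one-carbon expansion (step 3) → C10–C20 bond and γ-lactone → ring B and the oxygen bridge in one anionic cyclisation → ring C oxidised to the quinone last.
5. Stereochemistry: C5 from the chiral amine catalyst in step 3, which should convert both enantiomers of the racemic carbinol (its stereocentre is erased) into one keto aldehyde; C10 by substrate-controlled equatorial attack anti to the C5 side chain; C7 is fixed by the bridge.

Key step: step 3

Assumption 1: electrophilic substitution of 9 is taken to occur para to the hindered C2 methoxy group (the future C8), as for 1,2,4-trimethoxybenzene and its 3-alkyl congeners; the last free position then becomes C9.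
Assumption 2: the sense of induction in step 3 is taken from the usual steric-shielding model of diarylprolinol silyl ether iminium ions; the antipodal catalyst would be used if the sense proves opposite.

**Step 1**
Reactants: 1 2,2-dimethylcyclopentan-1-one
Product: 2 rac-1-ethenyl-2,2-dimethylcyclopentan-1-ol
Conditions: CH2=CHMgBr, THF, 0 °C → rt; then H2O
Reagents that add atoms: vinylmagnesium bromide, C=C[Mg]Br
Why: 1,2-addition of a vinyl Grignard reagent to the ketone; the carbinol centre is made racemic on purpose because step 3 destroys it.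

**Step 2**
Reactants: 2 rac-1-ethenyl-2,2-dimethylcyclopentan-1-ol
Product: 3 rac-(E)-3-(1-hydroxy-2,2-dimethylcyclopentyl)prop-2-enal
Conditions: (E)-crotonaldehyde (5 equiv), second-generation Hoveyda–Grubbs catalyst RuCl2(=CH-C6H4-2-OiPr)(H2IMes) (5 mol %), CH2Cl2, 40 °C
Reagents that add atoms: (E)-but-2-enal, C/C=C/C=O
Why: olefin cross-metathesis of a monosubstituted alkene bearing a free tertiary allylic hydroxyl with an excess of an enal partner should give the (E)-enal under thermodynamic control and leave the carbinol untouched.

**Step 3**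
Reactants: 3 rac-(E)-3-(1-hydroxy-2,2-dimethylcyclopentyl)prop-2-enal
Product: 4 (S)-2-(2,2-dimethyl-6-oxocyclohexyl)acetaldehyde
Conditions: (R)-2-{bis[3,5-bis(trifluoromethyl)phenyl][(trimethylsilyl)oxy]methyl}pyrrolidine (20 mol %), PhCO2H (20 mol %), PhMe, 40 °C
Reagents that add atoms: none
Why: Proposed new method: condensation of the enal with the chiral secondary amine gives an (E)-α,β-unsaturated iminium ion whose electron-poor β-carbon (C5) accepts the C4–C10 σ-bond of the neighbouring carbinol, aligned with the π* orbital at C5, in a semipinacol-type 1,2-shift pushed by the C10 hydroxyl; this gives the C10 ketone and an enamine that is hydrolysed to the aldehyde with turnover of the amine. The closest known reaction type is the amine-catalysed enantioselective vinylogous α-ketol rearrangement of β-(1-hydroxycyclobutyl) enones to ring-expanded 1,4-diketones; new here are the unstrained cyclopentanol donor, the enal acceptor and a racemic carbinol whose stereocentre is destroyed, and the shift should still run because a C=C and an O–H are exchanged for a C=O and a C–H (strongly exothermic), the γ-carbon carries no hydrogen so that no dienamine can divert the iminium ion, and the migrating carbon is fully substituted. No ring is closed by cyclisation: six-membered ring A arises from the five-membered ring by a suprafacial one-carbon 1,2-shift that inserts C5 between C4 and C10. The only new stereocentre, C5, is controlled by the catalyst, whose diarylsilyloxymethyl group covers one face of the iminium ion so that C4 must arrive on the open face, which the usual shielding model predicts to give (S) with the (R)-amine; because rotation about C5–C10 lets either enantiomer of 3 place C4 on that face and C10 ends as a carbonyl, both enantiomers should converge on (S)-4. The step needs migration of C4 and not of C1, which the higher migratory aptitude of the quaternary carbon and the relief of the C4/C10 congestion should secure, and it needs catalyst control to dominate over the resident carbinol centre in both enantiomers of 3.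

**Step 4**
Reactants: 4 (S)-2-(2,2-dimethyl-6-oxocyclohexyl)acetaldehyde
Product: 6 methyl (S)-2-(2,2-dimethyl-6-oxocyclohexyl)acetate, via keto acid 5 (not isolated)
Conditions: NaClO2, NaH2PO4, 2-methylbut-2-ene, t-BuOH/H2O, 0 °C → rt; then TMSCHN2, PhMe/MeOH, 0 °C
Reagents that add atoms: sodium chlorite, [Na+].[O-]Cl=O; trimethylsilyldiazomethane, C[Si](C)(C)C=[N+]=[N-]
Why: Pinnick oxidation converts the aldehyde into the acid under buffered conditions that do not enolise the C10 ketone (so C5 is kept), and the crude acid is methylated with TMSCHN2.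

**Step 5**
Reactants: 7 1,2,4-trimethoxybenzene
Product: 8 2-(2,3,6-trimethoxyphenyl)propan-2-ol
Conditions: n-BuLi, THF, 0 °C → rt; then acetone, −78 °C → rt; then H2O
Reagents that add atoms: acetone, CC(C)=O
Why: directed ortho-lithiation at C3 of 7, the position flanked by two methoxy groups, followed by addition of the aryllithium to acetone.

**Step 6**
Reactants: 8 2-(2,3,6-trimethoxyphenyl)propan-2-ol
Product: 9 1,2,4-trimethoxy-3-(propan-2-yl)benzene
Conditions: Et3SiH, CF3CO2H, CH2Cl2, 0 °C → rt
Reagents that add atoms: none
Why: ionic hydrogenation, in which the tertiary benzylic cation stabilised by two ortho-methoxy groups forms in CF3CO2H and is captured by hydride from Et3SiH.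

**Step 7**
Reactants: 9 1,2,4-trimethoxy-3-(propan-2-yl)benzene
Product: 10 1-bromo-2,4,5-trimethoxy-3-(propan-2-yl)benzene
Conditions: NBS (1.0 equiv), MeCN, 0 °C → rt
Reagents that add atoms: N-bromosuccinimide, O=C1CCC(=O)N1Br
Why: electrophilic aromatic bromination at the free position para to the C2 methoxy group (future C8), by analogy with 1,2,4-trimethoxybenzene and its 3-alkyl congeners; one equivalent of NBS should avoid dibromination.

**Step 8**
Reactants: 10 1-bromo-2,4,5-trimethoxy-3-(propan-2-yl)benzene
Product: 11 1-bromo-2-(bromomethyl)-3,4,6-trimethoxy-5-(propan-2-yl)benzene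
Conditions: (CH2O)n, HBr (33% in AcOH), 50 °C
Reagents that add atoms: formaldehyde (from paraformaldehyde), C=O; hydrogen bromide, Br
Why: Blanc-type bromomethylation at the single remaining ring position, still activated by the ortho-methoxy group, installs C20 as a benzylic bromide.

**Step 9**
Reactants: 11 1-bromo-2-(bromomethyl)-3,4,6-trimethoxy-5-(propan-2-yl)benzene; 6 methyl (S)-2-(2,2-dimethyl-6-oxocyclohexyl)acetate
Product: 14 (3aS,7aS)-7a-{[2-bromo-3,5,6-trimethoxy-4-(propan-2-yl)phenyl]methyl}-4,4-dimethylhexahydro-1-benzofuran-2(3H)-one, via benzylic Grignard reagent 12 (not isolated), via hydroxy ester 13 (not isolated)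
Conditions: 11, Mg, Et2O, 0 °C; then 6, LaCl3·2LiCl (30 mol %), THF, −20 °C → rt; then H2O; p-TsOH (cat.), CH2Cl2, rt
Reagents that add atoms: none
Why: Grignard addition (Mg inserts into the benzylic C–Br bond faster than into the aryl C–Br bond, and LaCl3·2LiCl suppresses enolisation) to the ketone in preference to the ester; equatorial attack anti to the C5 side chain, the axial face being blocked by the axial C4 methyl group, sets C10 as (S) with oxygen cis to the acetate arm, and the alkoxide closes the cis-fused γ-lactone.

**Step 10**
Reactants: 14 (3aS,7aS)-7a-{[2-bromo-3,5,6-trimethoxy-4-(propan-2-yl)phenyl]methyl}-4,4-dimethylhexahydro-1-benzofuran-2(3H)-one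
Product: 16 (5S,7S,10S)-7,10-epoxy-11,12,14-trimethoxyicetexa-8,11,13-trien-7-ol, via aryllithium 15 (not isolated)
Conditions: t-BuLi (2.1 equiv), THF, −95 → −78 °C; then H2O
Reagents that add atoms: none
Why: Parham cyclisation, in which bromine–lithium exchange should outrun attack of t-BuLi on the lactone at −95 °C and the aryllithium adds to the lactone carbonyl C7 from the face of the C20 tether, closing ring B (seven-membered through carbon, six-membered through oxygen) and giving the bridged lithium hemiketalate in which C7 can only be (S).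

**Step 11**
Reactants: 16 (5S,7S,10S)-7,10-epoxy-11,12,14-trimethoxyicetexa-8,11,13-trien-7-ol
Product: 17 komaroviquinone
Conditions: (NH4)2Ce(NO3)6 (2.5 equiv), MeCN/H2O, 0 °C
Reagents that add atoms: water, O
Why: oxidative demethylation of the para-dimethoxy pair (C11/C14) gives the p-quinone with the C12 methoxy group kept as a vinylogous ester, and the hemiketal and the three stereocentres are not touched.

**Compound list**
1 | 2,2-dimethylcyclopentan-1-one | CC1(C)CCCC1=O | starting material
2 | rac-1-ethenyl-2,2-dimethylcyclopentan-1-ol | C=CC1(O)CCCC1(C)C | intermediate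
3 | rac-(E)-3-(1-hydroxy-2,2-dimethylcyclopentyl)prop-2-enal | O=C/C=C/C1(O)CCCC1(C)C | intermediate
4 | (S)-2-(2,2-dimethyl-6-oxocyclohexyl)acetaldehyde | O=CC[C@@H]1C(=O)CCCC1(C)C | intermediate
5 | (S)-2-(2,2-dimethyl-6-oxocyclohexyl)acetic acid | OC(=O)C[C@@H]1C(=O)CCCC1(C)C | intermediate (not isolated)
6 | methyl (S)-2-(2,2-dimethyl-6-oxocyclohexyl)acetate | COC(=O)C[C@@H]1C(=O)CCCC1(C)C | intermediate
7 | 1,2,4-trimethoxybenzene | COc1ccc(OC)c(OC)c1 | starting material
8 | 2-(2,3,6-trimethoxyphenyl)propan-2-ol | COc1ccc(OC)c(C(C)(C)O)c1OC | intermediate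
9 | 1,2,4-trimethoxy-3-(propan-2-yl)benzene | COc1ccc(OC)c(C(C)C)c1OC | intermediate
10 | 1-bromo-2,4,5-trimethoxy-3-(propan-2-yl)benzene | COc1cc(Br)c(OC)c(C(C)C)c1OC | intermediate
11 | 1-bromo-2-(bromomethyl)-3,4,6-trimethoxy-5-(propan-2-yl)benzene | COc1c(CBr)c(Br)c(OC)c(C(C)C)c1OC | intermediate
12 | {[2-bromo-3,5,6-trimethoxy-4-(propan-2-yl)phenyl]methyl}magnesium bromide | COc1c(C[Mg]Br)c(Br)c(OC)c(C(C)C)c1OC | intermediate (not isolated)
13 | methyl 2-[(1S,2S)-2-{[2-bromo-3,5,6-trimethoxy-4-(propan-2-yl)phenyl]methyl}-2-hydroxy-6,6-dimethylcyclohexyl]acetate (formed as its magnesium alkoxide) | COc1c(C[C@@]2(O)CCCC(C)(C)[C@@H]2CC(=O)OC)c(Br)c(OC)c(C(C)C)c1OC | intermediate (not isolated)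
14 | (3aS,7aS)-7a-{[2-bromo-3,5,6-trimethoxy-4-(propan-2-yl)phenyl]methyl}-4,4-dimethylhexahydro-1-benzofuran-2(3H)-one | COc1c(C[C@@]23CCCC(C)(C)[C@@H]2CC(=O)O3)c(Br)c(OC)c(C(C)C)c1OC | intermediate
15 | aryllithium of 14 (lithium in place of bromine at C8) | COc1c(C[C@@]23CCCC(C)(C)[C@@H]2CC(=O)O3)c([Li])c(OC)c(C(C)C)c1OC | intermediate (not isolated)
16 | (5S,7S,10S)-7,10-epoxy-11,12,14-trimethoxyicetexa-8,11,13-trien-7-ol (bridged hemiketal, arene stage) | COc1c(C(C)C)c(OC)c2c(C[C@@]34CCCC(C)(C)[C@@H]3C[C@]2(O)O4)c1OC | intermediate
17 | komaroviquinone, (5S,7S,10S) | COC1=C(C(C)C)C(=O)C2=C(C[C@@]34CCCC(C)(C)[C@@H]3C[C@]2(O)O4)C1=O | target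

**Totals**
Total step count: 11.
Longest linear sequence: 7 steps (steps 1–4 and 9–11 from 1; the arene branch, steps 5–8 and 9–11 from 7, is equally long).

**Steps most likely to fail**

Step 3 (the proposed new method). The catalyst may fail to override the resident carbinol centre for the mismatched enantiomer of 3, which would erode the enantiomeric purity at C5, and the unstrained ring may migrate slowly. The fallback sets out from 3 and comes back at 5, using only established operations. The shift is run without a chiral controller as the racemic amine-salt-mediated vinylogous α-ketol rearrangement (pyrrolidine/AcOH, PhMe, heat) to give racemic 2-(2,2-dimethyl-6-oxocyclohexyl)acetaldehyde F1. Oxidation with NaClO2 as in step 4 gives racemic 2-(2,2-dimethyl-6-oxocyclohexyl)acetic acid F2. Classical resolution by crystallisation with 1-phenylethylamine, whichever enantiomer deposits the salt of the (S)-acid, gives the diastereomerically pure 1-phenylethylammonium (S)-2-(2,2-dimethyl-6-oxocyclohexyl)acetate F3. Acidification frees 5, which is methylated to 6 as in the second half of step 4.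

Step 10. Proton transfer from the lactone α-methylene to the aryllithium (loss of the metal without ring closure), or direct attack of t-BuLi on the lactone, may compete with exchange and cyclisation. The fallback sets out from 14 and comes back at 16; it separates ring B closure from bridge formation and uses a non-enolisable-on-addition acyl acceptor. The lactone is opened with MeNH(OMe)·HCl/AlMe3 to N-methoxy-N-methyl-2-[(1S,2S)-2-{[2-bromo-3,5,6-trimethoxy-4-(propan-2-yl)phenyl]methyl}-2-hydroxy-6,6-dimethylcyclohexyl]acetamide F4. The tertiary hydroxyl is silylated (TMSOTf, 2,6-lutidine) to the trimethylsilyl ether of that amide F5. Bromine–lithium exchange (t-BuLi, −95 °C) with cyclisation onto the Weinreb amide gives the ring B ketone (5S,10S)-11,12,14-trimethoxy-10-[(trimethylsilyl)oxy]icetexa-8,11,13-trien-7-one F6. K2CO3/MeOH removes the silyl group, and the freed C10 hydroxyl closes onto C7 to give 16.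

Step 2. Metathesis at the hindered allylic carbinol may be slow, with catalyst decomposition and self-metathesis of the enal taking over. The fallback sets out from 1 and comes back at 3; it builds the enal by carbonyl addition and redox steps instead of metathesis. Dilithiated propargyl alcohol (HC≡CCH2OH, 2 n-BuLi, THF) adds to 1 to give rac-1-(3-hydroxyprop-1-yn-1-yl)-2,2-dimethylcyclopentan-1-ol F7. LiAlH4 in THF at reflux reduces the propargylic alkyne to rac-(E)-1-(3-hydroxyprop-1-en-1-yl)-2,2-dimethylcyclopentan-1-ol F8. MnO2 in CH2Cl2 oxidises only the primary allylic alcohol and gives 3.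

**Further compounds**
F1 | step 3 | rac-2-(2,2-dimethyl-6-oxocyclohexyl)acetaldehyde | O=CCC1C(=O)CCCC1(C)C
F2 | step 3 | rac-2-(2,2-dimethyl-6-oxocyclohexyl)acetic acid | OC(=O)CC1C(=O)CCCC1(C)C
F3 | step 3 | 1-phenylethylammonium (S)-2-(2,2-dimethyl-6-oxocyclohexyl)acetate (one amine enantiomer, its stereocentre left unspecified in the SMILES) | CC([NH3+])c1ccccc1.[O-]C(=O)C[C@@H]1C(=O)CCCC1(C)C
F4 | step 10 | N-methoxy-N-methyl-2-[(1S,2S)-2-{[2-bromo-3,5,6-trimethoxy-4-(propan-2-yl)phenyl]methyl}-2-hydroxy-6,6-dimethylcyclohexyl]acetamide | COc1c(C[C@@]2(O)CCCC(C)(C)[C@@H]2CC(=O)N(C)OC)c(Br)c(OC)c(C(C)C)c1OC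
F5 | step 10 | trimethylsilyl ether of F4 at the tertiary hydroxyl | COc1c(C[C@@]2(O[Si](C)(C)C)CCCC(C)(C)[C@@H]2CC(=O)N(C)OC)c(Br)c(OC)c(C(C)C)c1OC
F6 | step 10 | (5S,10S)-11,12,14-trimethoxy-10-[(trimethylsilyl)oxy]icetexa-8,11,13-trien-7-one | COc1c(C(C)C)c(OC)c2c(c1OC)C[C@@]1(O[Si](C)(C)C)CCCC(C)(C)[C@@H]1CC2=O
F7 | step 2 | rac-1-(3-hydroxyprop-1-yn-1-yl)-2,2-dimethylcyclopentan-1-ol | OCC#CC1(O)CCCC1(C)C
F8 | step 2 | rac-(E)-1-(3-hydroxyprop-1-en-1-yl)-2,2-dimethylcyclopentan-1-ol | OC/C=C/C1(O)CCCC1(C)C
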